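**Retrosynthetic overview** (cembrane numbering: ring C1–C14; C15(C17)–C16 on C1; C18/C19/C20 on C4/C8/C12; lactone ring O–C3–C2–C1–C15–C16)
1. Last step: Schenck ene reaction of the 7E-alkene gives C8–OOH and the 6E-alkene; before it, C4–OSiEt3 is cleaved to C4–OH.
2. Key disconnection C2–C3: an open-chain γ-iodo ester aldehyde (C2–I, C16 methyl ester, C3 aldehyde) is closed by a cobalt-catalysed alkylchromium addition to the 14-membered carbocycle; the C3 alkoxide then closes the δ-lactone.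
3. Enabling feature: C2 is the γ-carbon of the C16 ester (O–C3–C2–C1–C15–C16 is six-membered), so a C2 metal species needs no activating group and the new C3–O ends in the lactone; C3 is an aldehyde carbon on the fully substituted C4 (no enolisation, Felkin–Anh control by C4–OSiEt3).
4. Seco chain: a B-alkyl Suzuki–Miyaura coupling at C6–C7 joins a C3–C6 unit from (R)-2-methylglycidol to a C7–C16 bromoalkenyl γ-lactone built from pent-4-yn-1-ol (carboalumination, Johnson–Claisen, Shi epoxidation, butenolide, copper hydride reduction, methylation).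
5. Ring order: oxirane (C11–C12), then a temporary butenolide/γ-lactone (O on C2; sets C1 and C15; opened again), then the 14-membered carbocycle and the δ-lactone together in the key step.

Key step: step 19

Assumption: (R)-p-tol-BINAP is taken to be the ligand antipode whose copper hydride adds to the face of butenolide 10 that gives the 4S-lactone 11; if the sense proves opposite, (S)-p-tol-BINAP is used in step 9.

**Step 1**
Reactants: 1 pent-4-yn-1-ol
Product: 2 (4E)-5-bromo-4-methylpent-4-en-1-ol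
Conditions: AlMe3 (3 equiv), Cp2ZrCl2 (0.25 equiv), CH2Cl2, 0 °C → rt; then NBS, THF, −30 °C
Reagents that add atoms: trimethylaluminium (C[Al](C)C); N-bromosuccinimide (O=C1CCC(=O)N1Br)
Why: Negishi zirconium-catalysed syn-carboalumination puts the methyl group (C19) on the internal and aluminium on the terminal alkyne carbon, and bromination of the alkenylalane with retention should give the E-bromoalkene that fixes the C7=C8 geometry.

**Step 2**
Reactants: 2 (4E)-5-bromo-4-methylpent-4-en-1-ol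
Product: 3 (4E)-5-bromo-4-methylpent-4-enal
Conditions: Dess–Martin periodinane, NaHCO3, CH2Cl2, 0 °C → rt
Reagents that add atoms: none
Why: Dess–Martin oxidation of a primary alcohol to the aldehyde (C11) leaves the bromoalkene untouched.

**Step 3**
Reactants: 3 (4E)-5-bromo-4-methylpent-4-enal
Product: 4 (6E)-7-bromo-2,6-dimethylhepta-1,6-dien-3-ol (racemic)
Conditions: isopropenylmagnesium bromide, THF, −78 °C; aq. NH4Cl
Reagents that add atoms: isopropenylmagnesium bromide (CC(=C)[Mg]Br)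
Why: Grignard 1,2-addition brings in C12, C13 and C20; the carbinol centre is left racemic because it is destroyed in step 4.

**Step 4**
Reactants: 4 (6E)-7-bromo-2,6-dimethylhepta-1,6-dien-3-ol
Product: 5 ethyl (4E,8E)-9-bromo-4,8-dimethylnona-4,8-dienoate
Conditions: MeC(OEt)3 (6 equiv), EtCO2H (cat.), 140 °C, EtOH distilled off
Reagents that add atoms: triethyl orthoacetate (CC(OCC)(OCC)OCC)
Why: Johnson–Claisen [3,3]-rearrangement through a chair with the C10 chain equatorial should give the 11E-trisubstituted alkene and adds C14 and the C1 ester carbon.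

**Step 5**
Reactants: 5 ethyl (4E,8E)-9-bromo-4,8-dimethylnona-4,8-dienoate
Product: 6 ethyl 3-[(2S,3S)-3-[(3E)-4-bromo-3-methylbut-3-en-1-yl]-2-methyloxiran-2-yl]propanoate
Conditions: ent-Shi ketone (L-fructose-derived, 0.3 equiv), Oxone (KHSO5·0.5KHSO4·0.5K2SO4), K2CO3, Bu4NHSO4 (cat.), MeCN/(MeO)2CH2/aq. Na2B4O7–Na2EDTA buffer, 0 °C
Reagents that add atoms: potassium peroxymonosulfate ([K+].[O-]S(=O)(=O)OO)
Why: Shi epoxidation through the spiro dioxirane transition state should oxidise only the electron-rich trisubstituted alkene (the bromoalkene is deactivated), and the L-fructose-derived ketone is the antipode expected to give the 11S,12S-oxirane.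

**Step 6**
Reactants: 6 ethyl 3-[(2S,3S)-3-[(3E)-4-bromo-3-methylbut-3-en-1-yl]-2-methyloxiran-2-yl]propanoate
Product: 7 methyl 5-[(2S,3S)-3-[(3E)-4-bromo-3-methylbut-3-en-1-yl]-2-methyloxiran-2-yl]-3-oxopentanoate
Conditions: MeOAc (3 equiv), LDA (3.1 equiv), THF, −78 °C; then 6, −78 → −40 °C; AcOH
Reagents that add atoms: methyl acetate (CC(=O)OC)
Why: Crossed Claisen condensation with excess lithium enolate of methyl acetate turns the C1 ester into the β-keto ester and adds C15 and C16; the oxirane is inert to the enolate at low temperature.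

**Step 7**
Reactants: 7 methyl 5-[(2S,3S)-3-[(3E)-4-bromo-3-methylbut-3-en-1-yl]-2-methyloxiran-2-yl]-3-oxopentanoate
Product: 8 methyl (2Z)-5-[(2S,3S)-3-[(3E)-4-bromo-3-methylbut-3-en-1-yl]-2-methyloxiran-2-yl]-3-{[(trifluoromethyl)sulfonyl]oxy}pent-2-enoate
Conditions: NaH, THF, 0 °C; then PhNTf2, 0 °C → rt
Reagents that add atoms: N-phenylbis(trifluoromethanesulfonimide) (FC(F)(F)S(=O)(=O)N(c1ccccc1)S(=O)(=O)C(F)(F)F)
Why: O-sulfonylation of the chelated sodium enolate of a β-keto ester should give the Z-enol triflate, with the triflate cis to the ester as the later ring closure needs.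

**Step 8**
Reactants: 8 methyl (2Z)-5-[(2S,3S)-3-[(3E)-4-bromo-3-methylbut-3-en-1-yl]-2-methyloxiran-2-yl]-3-{[(trifluoromethyl)sulfonyl]oxy}pent-2-enoate
Product: 10 4-{2-[(2S,3S)-3-[(3E)-4-bromo-3-methylbut-3-en-1-yl]-2-methyloxiran-2-yl]ethyl}furan-2(5H)-one, via hydroxy enoate 9 (not isolated)
Conditions: Bu3SnCH2OH, Pd2(dba)3 (cat.), AsPh3, LiCl, NMP, 40 °C
Reagents that add atoms: (tributylstannyl)methanol (CCCC[Sn](CCCC)(CCCC)CO)
Why: Stille hydroxymethylation with retention places C2 (as CH2OH) cis to the ester so that the butenolide closes by itself; oxidative addition of zerovalent palladium should prefer the ester-activated enol triflate to the hindered bromoalkene.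

**Step 9**
Reactants: 10 4-{2-[(2S,3S)-3-[(3E)-4-bromo-3-methylbut-3-en-1-yl]-2-methyloxiran-2-yl]ethyl}furan-2(5H)-one
Product: 11 (4S)-4-{2-[(2S,3S)-3-[(3E)-4-bromo-3-methylbut-3-en-1-yl]-2-methyloxiran-2-yl]ethyl}oxolan-2-one
Conditions: CuCl (5 mol%), NaOtBu (5 mol%), (R)-p-tol-BINAP (5 mol%), (EtO)2MeSiH, t-BuOH, PhMe, 0 °C → rt
Reagents that add atoms: none
Why: Ligand-controlled asymmetric conjugate reduction of a β-substituted butenolide by a phosphine-bound copper hydride delivers hydride to C1 and so sets the C1 stereocentre; isolated alkenes, the bromoalkene and the oxirane are not reduced.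

**Step 10**
Reactants: 11 (4S)-4-{2-[(2S,3S)-3-[(3E)-4-bromo-3-methylbut-3-en-1-yl]-2-methyloxiran-2-yl]ethyl}oxolan-2-one
Product: 12 (3S,4S)-4-{2-[(2S,3S)-3-[(3E)-4-bromo-3-methylbut-3-en-1-yl]-2-methyloxiran-2-yl]ethyl}-3-methyloxolan-2-one
Conditions: LDA, THF, −78 °C; MeI, −78 → −40 °C
Reagents that add atoms: iodomethane (CI)
Why: Alkylation of the γ-lactone enolate takes place anti to the C1 substituent, so the C17 methyl group should enter trans and set C15.

**Step 11**
Reactants: 13 [(2R)-2-methyloxiran-2-yl]methanol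
Product: 14 (2S)-2-{[(4-methoxybenzyl)oxy]methyl}-2-methyloxirane
Conditions: NaH, 4-methoxybenzyl chloride, Bu4NI (cat.), THF/DMF, 0 °C → rt
Reagents that add atoms: 4-methoxybenzyl chloride (COc1ccc(CCl)cc1)
Why: Williamson etherification protects the future C3 oxygen; a Payne rearrangement of this alkoxide is degenerate and does not erode the C4 configuration.

**Step 12**
Reactants: 14 (2S)-2-{[(4-methoxybenzyl)oxy]methyl}-2-methyloxirane
Product: 15 (2S)-1-[(4-methoxybenzyl)oxy]-2-methylbut-3-en-2-ol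
Conditions: Me3SI (3 equiv), n-BuLi (3 equiv), THF, −10 °C → rt
Reagents that add atoms: trimethylsulfonium iodide (C[S+](C)C.[I-])
Why: Excess dimethylsulfonium methylide opens the oxirane at its CH2 and the resulting sulfonium salt eliminates, a one-carbon homologation to the tertiary allylic alcohol that does not touch the quaternary C4 centre.

**Step 13**
Reactants: 15 (2S)-1-[(4-methoxybenzyl)oxy]-2-methylbut-3-en-2-ol
Product: 16 triethyl{[(2S)-1-[(4-methoxybenzyl)oxy]-2-methylbut-3-en-2-yl]oxy}silane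
Conditions: Et3SiOTf, 2,6-lutidine, CH2Cl2, −78 → 0 °C
Reagents that add atoms: triethylsilyl trifluoromethanesulfonate (CC[Si](CC)(CC)OS(=O)(=O)C(F)(F)F)
Why: Silylation of the tertiary alcohol with the silyl triflate installs the bulky, non-chelating C4 ether that the Felkin–Anh addition of step 19 relies on.

**Step 14**
Reactants: 16 triethyl{[(2S)-1-[(4-methoxybenzyl)oxy]-2-methylbut-3-en-2-yl]oxy}silane; 12 (3S,4S)-4-{2-[(2S,3S)-3-[(3E)-4-bromo-3-methylbut-3-en-1-yl]-2-methyloxiran-2-yl]ethyl}-3-methyloxolan-2-one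
Product: 18 (3S,4S)-3-methyl-4-[2-((2S,3S)-3-{(3E,7S)-8-[(4-methoxybenzyl)oxy]-3,7-dimethyl-7-[(triethylsilyl)oxy]oct-3-en-1-yl}-2-methyloxiran-2-yl)ethyl]oxolan-2-one, via B-alkyl borane 17 (not isolated)
Conditions: 16, 9-BBN, THF, rt → 40 °C; then 12, Pd(dppf)Cl2 (5 mol%), AsPh3, aq. K3PO4, DMF, rt
Reagents that add atoms: none
Why: Anti-Markovnikov hydroboration of the vinyl group and B-alkyl Suzuki–Miyaura coupling with the alkenyl bromide form C6–C7 with retention of the 7E geometry.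

**Step 15**
Reactants: 18 (3S,4S)-3-methyl-4-[2-((2S,3S)-3-{(3E,7S)-8-[(4-methoxybenzyl)oxy]-3,7-dimethyl-7-[(triethylsilyl)oxy]oct-3-en-1-yl}-2-methyloxiran-2-yl)ethyl]oxolan-2-one
Product: 20 methyl (2S,3S)-3-(hydroxymethyl)-5-[(2S,3S)-3-{(3E,7S)-8-[(4-methoxybenzyl)oxy]-3,7-dimethyl-7-[(triethylsilyl)oxy]oct-3-en-1-yl}-2-methyloxiran-2-yl]-2-methylpentanoate, via lithium carboxylate 19 (not isolated)
Conditions: LiOH, THF/H2O, 0 °C → rt; evaporate; MeI, DMF, 0 °C; used at once
Reagents that add atoms: lithium hydroxide ([Li+].[OH-]); iodomethane (CI)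
Why: Saponification of the γ-lactone and O-alkylation of the dry carboxylate under neutral conditions give the γ-hydroxy methyl ester without acid or base that would close the lactone again.

**Step 16**
Reactants: 20 methyl (2S,3S)-3-(hydroxymethyl)-5-[(2S,3S)-3-{(3E,7S)-8-[(4-methoxybenzyl)oxy]-3,7-dimethyl-7-[(triethylsilyl)oxy]oct-3-en-1-yl}-2-methyloxiran-2-yl]-2-methylpentanoate
Product: 21 methyl (2S,3S)-3-(iodomethyl)-5-[(2S,3S)-3-{(3E,7S)-8-[(4-methoxybenzyl)oxy]-3,7-dimethyl-7-[(triethylsilyl)oxy]oct-3-en-1-yl}-2-methyloxiran-2-yl]-2-methylpentanoate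
Conditions: I2, PPh3, imidazole, CH2Cl2, 0 °C
Reagents that add atoms: iodine (II)
Why: Appel iodination of the primary alcohol is fast at 0 °C under imidazole buffer and gives the C2 iodide.

**Step 17**
Reactants: 21 methyl (2S,3S)-3-(iodomethyl)-5-[(2S,3S)-3-{(3E,7S)-8-[(4-methoxybenzyl)oxy]-3,7-dimethyl-7-[(triethylsilyl)oxy]oct-3-en-1-yl}-2-methyloxiran-2-yl]-2-methylpentanoate
Product: 22 methyl (2S,3S)-5-[(2S,3S)-3-{(3E,7S)-8-hydroxy-3,7-dimethyl-7-[(triethylsilyl)oxy]oct-3-en-1-yl}-2-methyloxiran-2-yl]-3-(iodomethyl)-2-methylpentanoate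
Conditions: DDQ, CH2Cl2/pH 7 buffer, 0 °C
Reagents that add atoms: none
Why: Oxidative cleavage of the 4-methoxybenzyl ether by DDQ under buffered conditions frees the C3 alcohol without touching the iodide, the oxirane, the alkene or the silyl ether.

**Step 18**
Reactants: 22 methyl (2S,3S)-5-[(2S,3S)-3-{(3E,7S)-8-hydroxy-3,7-dimethyl-7-[(triethylsilyl)oxy]oct-3-en-1-yl}-2-methyloxiran-2-yl]-3-(iodomethyl)-2-methylpentanoate
Product: 23 methyl (2S,3S)-5-[(2S,3S)-3-{(3E,7S)-3,7-dimethyl-8-oxo-7-[(triethylsilyl)oxy]oct-3-en-1-yl}-2-methyloxiran-2-yl]-3-(iodomethyl)-2-methylpentanoate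
Conditions: Dess–Martin periodinane, NaHCO3, CH2Cl2, 0 °C; used at once
Reagents that add atoms: none
Why: Dess–Martin oxidation gives the C3 aldehyde, which cannot enolise because C4 is fully substituted.

**Step 19**
Reactants: 23 methyl (2S,3S)-5-[(2S,3S)-3-{(3E,7S)-3,7-dimethyl-8-oxo-7-[(triethylsilyl)oxy]oct-3-en-1-yl}-2-methyloxiran-2-yl]-3-(iodomethyl)-2-methylpentanoate
Product: 25 (1R,3R,4S,7E,11S,12S,15S)-11,12-epoxy-4-[(triethylsilyl)oxy]cembr-7-en-16,3-olide, via macrocyclic hydroxy ester 24 (not isolated)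
Conditions: CrCl2 (10 equiv, nickel-free), cobalt phthalocyanine (Co(C32H16N8), 0.2 equiv), DMF, 30 °C, 23 added over 12 h (final 2 mM); aq. work-up; then Ti(OiPr)4 (0.3 equiv), PhMe, 60 °C
Reagents that add atoms: none
Why: Proposed new method: cobalt phthalocyanine is reduced by CrCl2 to a monovalent cobalt nucleophile that takes up the primary C2 iodide, homolysis of the alkyl–cobalt bond and capture of the C2 radical by a second divalent chromium give a persistent, non-basic alkyl–CrCl2 species that adds to the C3 aldehyde, and the closest known reactions are the cobalt-catalysed CrCl2 alkylation of aldehydes by primary alkyl iodides between two molecules (Takai–Utimoto) and Nozaki–Hiyama–Kishi macrocyclisations of alkenyl and allyl halides. The C2–C3 bond closes the 14-membered carbocycle in a 14-exo-trig addition to the carbonyl group, and O3 then closes the six-membered lactone by 6-exo-trig acyl substitution at C16 with loss of methanol, so the bridged bicycle arises from an open chain. C3 is set by Felkin–Anh addition to the α-quaternary, non-chelating α-silyloxy aldehyde (C4–OSiEt3 anti to the incoming C2, which passes the C18 methyl group and not C5), which should give the 3R,4S relationship; C1, C4, C11, C12 and C15 are carried in unchanged. Only the 3R epimer can hold the C1 and C3 ring bonds and the C15 methyl group all equatorial on the lactone, so lactonisation should favour it, and a 3S hydroxy ester, if formed, is expected to stay open and be removed. The step needs chemoselectivity for the aldehyde over the methyl ester and the oxirane, which organochromium reagents show, and ring closure over oligomerisation, which slow addition at high dilution and the long life of the alkylchromium should secure; the C2 radical has no alkene within five or six atoms and the γ-iodo ester meets no base, so radical cyclisation and cyclopropane formation are not expected.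

**Step 20**
Reactants: 25 (1R,3R,4S,7E,11S,12S,15S)-11,12-epoxy-4-[(triethylsilyl)oxy]cembr-7-en-16,3-olide
Product: 26 (1R,3R,4S,7E,11S,12S,15S)-11,12-epoxy-4-hydroxycembr-7-en-16,3-olide
Conditions: Bu4NF, AcOH, THF, 0 °C → rt
Reagents that add atoms: none
Why: Buffered fluoride desilylation frees the tertiary C4 alcohol without opening the lactone or the oxirane.

**Step 21**
Reactants: 26 (1R,3R,4S,7E,11S,12S,15S)-11,12-epoxy-4-hydroxycembr-7-en-16,3-olide
Product: 27 (1R,3R,4S,6E,8S,11S,12S,15S)-11,12-epoxy-8-hydroperoxy-4-hydroxycembr-6-en-16,3-olide (target)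
Conditions: O2, tetraphenylporphyrin (cat.), visible light, CH2Cl2, 0 °C; no reductive work-up
Reagents that add atoms: oxygen (O=O)
Why: Schenck ene reaction of singlet oxygen with the only alkene: bonding of O2 to C8 with abstraction of a C6 hydrogen on the more crowded (C6/C19) side of the 7E-alkene (cis effect) moves the double bond to 6E and creates the tertiary hydroperoxide, the 8S configuration resting on attack at the more exposed face of the macrocycle; the 7-hydroperoxy-8(19)-ene regioisomer and the C8 epimer are the expected by-products.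

**Compound list**
1 | pent-4-yn-1-ol | C#CCCCO | starting material
2 | (4E)-5-bromo-4-methylpent-4-en-1-ol | OCCC/C(C)=C/Br | intermediate
3 | (4E)-5-bromo-4-methylpent-4-enal | O=CCC/C(C)=C/Br | intermediate
4 | (6E)-7-bromo-2,6-dimethylhepta-1,6-dien-3-ol (racemic) | C=C(C)C(O)CC/C(C)=C/Br | intermediate
5 | ethyl (4E,8E)-9-bromo-4,8-dimethylnona-4,8-dienoate | CCOC(=O)CC/C(C)=C/CC/C(C)=C/Br | intermediate
6 | ethyl 3-[(2S,3S)-3-[(3E)-4-bromo-3-methylbut-3-en-1-yl]-2-methyloxiran-2-yl]propanoate | CCOC(=O)CC[C@]1(C)O[C@H]1CC/C(C)=C/Br | intermediate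
7 | methyl 5-[(2S,3S)-3-[(3E)-4-bromo-3-methylbut-3-en-1-yl]-2-methyloxiran-2-yl]-3-oxopentanoate | COC(=O)CC(=O)CC[C@]1(C)O[C@H]1CC/C(C)=C/Br | intermediate
8 | methyl (2Z)-5-[(2S,3S)-3-[(3E)-4-bromo-3-methylbut-3-en-1-yl]-2-methyloxiran-2-yl]-3-{[(trifluoromethyl)sulfonyl]oxy}pent-2-enoate | COC(=O)/C=C(\OS(=O)(=O)C(F)(F)F)CC[C@]1(C)O[C@H]1CC/C(C)=C/Br | intermediate
9 | methyl (2Z)-5-[(2S,3S)-3-[(3E)-4-bromo-3-methylbut-3-en-1-yl]-2-methyloxiran-2-yl]-3-(hydroxymethyl)pent-2-enoate (not isolated) | COC(=O)/C=C(\CO)CC[C@]1(C)O[C@H]1CC/C(C)=C/Br | intermediate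
10 | 4-{2-[(2S,3S)-3-[(3E)-4-bromo-3-methylbut-3-en-1-yl]-2-methyloxiran-2-yl]ethyl}furan-2(5H)-one | O=C1OCC(CC[C@]2(C)O[C@H]2CC/C(C)=C/Br)=C1 | intermediate
11 | (4S)-4-{2-[(2S,3S)-3-[(3E)-4-bromo-3-methylbut-3-en-1-yl]-2-methyloxiran-2-yl]ethyl}oxolan-2-one | O=C1C[C@H](CC[C@]2(C)O[C@H]2CC/C(C)=C/Br)CO1 | intermediate
12 | (3S,4S)-4-{2-[(2S,3S)-3-[(3E)-4-bromo-3-methylbut-3-en-1-yl]-2-methyloxiran-2-yl]ethyl}-3-methyloxolan-2-one | O=C1[C@@H](C)[C@H](CC[C@]2(C)O[C@H]2CC/C(C)=C/Br)CO1 | intermediate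
13 | [(2R)-2-methyloxiran-2-yl]methanol ((R)-2-methylglycidol) | C[C@@]1(CO)CO1 | starting material
14 | (2S)-2-{[(4-methoxybenzyl)oxy]methyl}-2-methyloxirane | C[C@@]1(COCc2ccc(OC)cc2)CO1 | intermediate
15 | (2S)-1-[(4-methoxybenzyl)oxy]-2-methylbut-3-en-2-ol | C[C@@](O)(COCc1ccc(OC)cc1)C=C | intermediate
16 | triethyl{[(2S)-1-[(4-methoxybenzyl)oxy]-2-methylbut-3-en-2-yl]oxy}silane | C[C@@](O[Si](CC)(CC)CC)(COCc1ccc(OC)cc1)C=C | intermediate
17 | 9-[(3S)-4-[(4-methoxybenzyl)oxy]-3-methyl-3-[(triethylsilyl)oxy]butyl]-9-borabicyclo[3.3.1]nonane (not isolated) | C[C@@](O[Si](CC)(CC)CC)(COCc1ccc(OC)cc1)CCB1C2CCCC1CCC2 | intermediate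
18 | (3S,4S)-3-methyl-4-[2-((2S,3S)-3-{(3E,7S)-8-[(4-methoxybenzyl)oxy]-3,7-dimethyl-7-[(triethylsilyl)oxy]oct-3-en-1-yl}-2-methyloxiran-2-yl)ethyl]oxolan-2-one | O=C1[C@@H](C)[C@H](CC[C@]2(C)O[C@H]2CC/C(C)=C/CC[C@](C)(O[Si](CC)(CC)CC)COCc2ccc(OC)cc2)CO1 | intermediate
19 | lithium (2S,3S)-3-(hydroxymethyl)-5-[(2S,3S)-3-{(3E,7S)-8-[(4-methoxybenzyl)oxy]-3,7-dimethyl-7-[(triethylsilyl)oxy]oct-3-en-1-yl}-2-methyloxiran-2-yl]-2-methylpentanoate (not isolated) | [Li+].[O-]C(=O)[C@@H](C)[C@@H](CO)CC[C@]1(C)O[C@H]1CC/C(C)=C/CC[C@](C)(O[Si](CC)(CC)CC)COCc1ccc(OC)cc1 | intermediate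
20 | methyl (2S,3S)-3-(hydroxymethyl)-5-[(2S,3S)-3-{(3E,7S)-8-[(4-methoxybenzyl)oxy]-3,7-dimethyl-7-[(triethylsilyl)oxy]oct-3-en-1-yl}-2-methyloxiran-2-yl]-2-methylpentanoate | COC(=O)[C@@H](C)[C@@H](CO)CC[C@]1(C)O[C@H]1CC/C(C)=C/CC[C@](C)(O[Si](CC)(CC)CC)COCc1ccc(OC)cc1 | intermediate
21 | methyl (2S,3S)-3-(iodomethyl)-5-[(2S,3S)-3-{(3E,7S)-8-[(4-methoxybenzyl)oxy]-3,7-dimethyl-7-[(triethylsilyl)oxy]oct-3-en-1-yl}-2-methyloxiran-2-yl]-2-methylpentanoate | COC(=O)[C@@H](C)[C@@H](CI)CC[C@]1(C)O[C@H]1CC/C(C)=C/CC[C@](C)(O[Si](CC)(CC)CC)COCc1ccc(OC)cc1 | intermediate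
22 | methyl (2S,3S)-5-[(2S,3S)-3-{(3E,7S)-8-hydroxy-3,7-dimethyl-7-[(triethylsilyl)oxy]oct-3-en-1-yl}-2-methyloxiran-2-yl]-3-(iodomethyl)-2-methylpentanoate | COC(=O)[C@@H](C)[C@@H](CI)CC[C@]1(C)O[C@H]1CC/C(C)=C/CC[C@](C)(O[Si](CC)(CC)CC)CO | intermediate
23 | methyl (2S,3S)-5-[(2S,3S)-3-{(3E,7S)-3,7-dimethyl-8-oxo-7-[(triethylsilyl)oxy]oct-3-en-1-yl}-2-methyloxiran-2-yl]-3-(iodomethyl)-2-methylpentanoate | COC(=O)[C@@H](C)[C@@H](CI)CC[C@]1(C)O[C@H]1CC/C(C)=C/CC[C@](C)(O[Si](CC)(CC)CC)C=O | intermediate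
24 | methyl (1R,3R,4S,7E,11S,12S,15S)-11,12-epoxy-3-hydroxy-4-[(triethylsilyl)oxy]cembr-7-en-16-oate (not isolated) | COC(=O)[C@@H](C)[C@H]1C[C@@H](O)[C@@](C)(O[Si](CC)(CC)CC)CC/C=C(C)/CC[C@@H]2O[C@@]2(C)CC1 | intermediate
25 | (1R,3R,4S,7E,11S,12S,15S)-11,12-epoxy-4-[(triethylsilyl)oxy]cembr-7-en-16,3-olide | C[C@@H]1C(=O)O[C@@H]2C[C@H]1CC[C@]1(C)O[C@H]1CC/C(C)=C/CC[C@]2(C)O[Si](CC)(CC)CC | intermediate
26 | (1R,3R,4S,7E,11S,12S,15S)-11,12-epoxy-4-hydroxycembr-7-en-16,3-olide | C[C@@H]1C(=O)O[C@@H]2C[C@H]1CC[C@]1(C)O[C@H]1CC/C(C)=C/CC[C@]2(C)O | intermediate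
27 | (1R,3R,4S,6E,8S,11S,12S,15S)-11,12-epoxy-8-hydroperoxy-4-hydroxycembr-6-en-16,3-olide | C[C@@H]1C(=O)O[C@@H]2C[C@H]1CC[C@]1(C)O[C@H]1CC[C@](C)(OO)/C=C/C[C@]2(C)O | target

**Step count and risks**
Total steps: 21. Longest linear sequence: 18 (steps 1–10 and 14–21).

Steps most likely to fail:

1. Step 19 (Proposed new method). The alkylchromium may be protonated, or may couple between molecules, before the 14-membered ring closes; facial selectivity at C3 may also be low. The fallback uses known reactions only: C2–C3 is made between two small molecules and the ring is closed at C6–C7. It sets out from 12 and 16. Lactone 12 is opened and iodinated as in steps 15 and 16, giving by way of lithium carboxylate F1 and hydroxy ester F2 the bromoalkenyl iodo ester F3. Silyl ether 16 is deprotected with DDQ to alcohol F4 and oxidised with Dess–Martin periodinane to aldehyde F5. CrCl2 with catalytic cobalt phthalocyanine (the intermolecular Takai–Utimoto alkylation; nickel-free CrCl2 leaves the bromoalkene alone) joins F3 and F5 to the open-chain hydroxy ester F6. Ti(OiPr)4 closes F6 to δ-lactone F7, at which stage C3 epimers can be separated. Hydroboration of the vinyl group with 9-BBN gives borane F8, and an intramolecular B-alkyl Suzuki–Miyaura coupling (Pd(dppf)Cl2, AsPh3, aq. K3PO4, slow addition) closes the ring and comes back to the route at 25.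

2. Step 21. Singlet oxygen may attack the wrong face at C8 or abstract a C19 hydrogen, giving the C8 epimer or the 7-hydroperoxy-8(19)-ene. The fallback changes the order of events so that the ene reaction meets a different substrate: it sets out from 25, whose bulky silyl ether and missing free hydroxyl change the conformation and hydrogen bonding around C4–C8. Photooxygenation of 25 under the conditions of step 21 gives silyl ether hydroperoxide F10, and buffered Bu4NF then removes the silyl group and comes back to the route at 27.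

3. Step 8. Transmetalation of the hydroxymethylstannane is slow, so oxidative addition to the bromoalkene or loss of the Z geometry may compete. The fallback uses copper in place of palladium and silicon as a masked hydroxyl. It sets out from 8: copper-catalysed addition–elimination of (isopropoxydimethylsilyl)methylmagnesium chloride (CuI cat., THF, −40 °C) should replace the triflate with retention and give silylmethyl enoate F9. Tamao–Fleming oxidation (KF, KHCO3, H2O2, THF/MeOH) then gives hydroxy enoate 9, which lactonises and comes back to the route at 10.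

**Further compounds**
F1 | step 19 | lithium (2S,3S)-5-[(2S,3S)-3-[(3E)-4-bromo-3-methylbut-3-en-1-yl]-2-methyloxiran-2-yl]-3-(hydroxymethyl)-2-methylpentanoate | [Li+].[O-]C(=O)[C@@H](C)[C@@H](CO)CC[C@]1(C)O[C@H]1CC/C(C)=C/Br
F2 | step 19 | methyl (2S,3S)-5-[(2S,3S)-3-[(3E)-4-bromo-3-methylbut-3-en-1-yl]-2-methyloxiran-2-yl]-3-(hydroxymethyl)-2-methylpentanoate | COC(=O)[C@@H](C)[C@@H](CO)CC[C@]1(C)O[C@H]1CC/C(C)=C/Br
F3 | step 19 | methyl (2S,3S)-5-[(2S,3S)-3-[(3E)-4-bromo-3-methylbut-3-en-1-yl]-2-methyloxiran-2-yl]-3-(iodomethyl)-2-methylpentanoate | COC(=O)[C@@H](C)[C@@H](CI)CC[C@]1(C)O[C@H]1CC/C(C)=C/Br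
F4 | step 19 | (2S)-2-methyl-2-[(triethylsilyl)oxy]but-3-en-1-ol | C[C@@](O[Si](CC)(CC)CC)(CO)C=C
F5 | step 19 | (2S)-2-methyl-2-[(triethylsilyl)oxy]but-3-enal | C[C@@](O[Si](CC)(CC)CC)(C=O)C=C
F6 | step 19 | methyl (2S,3R,5R,6S)-3-{2-[(2S,3S)-3-[(3E)-4-bromo-3-methylbut-3-en-1-yl]-2-methyloxiran-2-yl]ethyl}-5-hydroxy-2,6-dimethyl-6-[(triethylsilyl)oxy]oct-7-enoate | COC(=O)[C@@H](C)[C@@H](C[C@@H](O)[C@@](C)(O[Si](CC)(CC)CC)C=C)CC[C@]1(C)O[C@H]1CC/C(C)=C/Br
F7 | step 19 | (3S,4R,6R)-4-{2-[(2S,3S)-3-[(3E)-4-bromo-3-methylbut-3-en-1-yl]-2-methyloxiran-2-yl]ethyl}-3-methyl-6-{(2S)-2-[(triethylsilyl)oxy]but-3-en-2-yl}oxan-2-one | C[C@@H]1C(=O)O[C@H](C[C@H]1CC[C@]1(C)O[C@H]1CC/C(C)=C/Br)[C@@](C)(O[Si](CC)(CC)CC)C=C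
F8 | step 19 | B-alkyl-9-borabicyclo[3.3.1]nonane from hydroboration of the vinyl group of F7 | C[C@@H]1C(=O)O[C@H](C[C@H]1CC[C@]1(C)O[C@H]1CC/C(C)=C/Br)[C@@](C)(O[Si](CC)(CC)CC)CCB1C2CCCC1CCC2
F9 | step 8 | methyl (2Z)-5-[(2S,3S)-3-[(3E)-4-bromo-3-methylbut-3-en-1-yl]-2-methyloxiran-2-yl]-3-{[dimethyl(propan-2-yloxy)silyl]methyl}pent-2-enoate | COC(=O)/C=C(\C[Si](C)(C)OC(C)C)CC[C@]1(C)O[C@H]1CC/C(C)=C/Br
F10 | step 21 | (1R,3R,4S,6E,8S,11S,12S,15S)-11,12-epoxy-8-hydroperoxy-4-[(triethylsilyl)oxy]cembr-6-en-16,3-olide | C[C@@H]1C(=O)O[C@@H]2C[C@H]1CC[C@]1(C)O[C@H]1CC[C@](C)(OO)/C=C/C[C@]2(C)O[Si](CC)(CC)CC
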